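**Retrosynthetic overview**
- The target is the (2S)-flavanone 5-hydroxy-2-(2-hydroxy-6-methoxyphenyl)-6,7,8-trimethoxychroman-4-one. Its C4 carbonyl, free C5 hydroxyl and free C2' hydroxyl are installed last, on an (S)-2-aryl-5,6,7,8-tetramethoxychroman. The sequence is C2'-O-acetylation, C4 oxidation (DDQ/H2O, then Dess–Martin), peri-selective C5 demethylation and acetate removal.
- The strategy rests on this feature: O1–C8a–C4a–C4 of ring A is the four-atom unit of an ortho-quinone methide, and C2–C3 is the vinyl group of a styrene whose ring B has a free C2' hydroxyl ortho to that vinyl group. Ring C is therefore cut at C3–C4 and O1–C2 (oxa-[4+2] under a chiral phosphoric acid).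
- The quinone methide precursor is a tetramethoxy salicyl alcohol, made from 1,2,3,4-tetramethoxybenzene by formylation, Baeyer–Villiger oxidation, ortho-formylation and reduction. The styrene is made from 2-hydroxy-6-methoxybenzaldehyde by Wittig methylenation.
- Ring order: rings A and B are bought; ring C is the only ring formed (step 6), together with the single stereocentre C2.

Key step: step 6

Remark: the sense of induction of a BINOL phosphoric acid with an unsubstituted methide carbon cannot be derived from the aryl-substituted cases; the acid is defined as the enantiomer that gives the (S)-chroman.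

**Step 1**
Reactants: 1 1,2,3,4-tetramethoxybenzene
Product: 3 2,3,4,5-tetramethoxybenzaldehyde, via iminium salt 2 (not isolated)
Conditions: POCl3 (1.5 equiv), DMF, 0 to 75 °C; then ice-water
Reagents that add atoms: N,N-dimethylformamide CN(C)C=O; water O
Why: Vilsmeier–Haack formylation: the two free ring positions of 1 are equivalent by symmetry and each is activated by a para and an ortho methoxyl, so one iminium salt 2 should form and hydrolyse to aldehyde 3.

**Step 2**
Reactants: 3 2,3,4,5-tetramethoxybenzaldehyde
Product: 5 2,3,4,5-tetramethoxyphenol, via aryl formate 4 (not isolated)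
Conditions: mCPBA (1.3 equiv), CH2Cl2, 0 °C to rt; aq. NaHCO3 wash; then K2CO3 (cat.), MeOH, rt
Reagents that add atoms: mCPBA OOC(=O)c1cccc(Cl)c1
Why: Baeyer–Villiger (Dakin-type) oxidation, in which the electron-rich aryl group migrates to give formate 4, which mild methanolysis should convert to the phenol without touching the methyl ethers.

**Step 3**
Reactants: 5 2,3,4,5-tetramethoxyphenol
Product: 6 2-hydroxy-3,4,5,6-tetramethoxybenzaldehyde
Conditions: MgCl2 (2 equiv), Et3N (4 equiv), paraformaldehyde (6 equiv), MeCN, reflux, argon; then aq. HCl
Reagents that add atoms: formaldehyde (as paraformaldehyde) C=O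
Why: Magnesium-mediated ortho-formylation (Casnati–Skattebøl conditions): the magnesium phenoxide delivers formaldehyde to the one free position ortho to the hydroxyl, and a second formaldehyde accepts hydride from the benzylic alkoxide, leaving the salicylaldehyde.

**Step 4**
Reactants: 6 2-hydroxy-3,4,5,6-tetramethoxybenzaldehyde
Product: 7 6-(hydroxymethyl)-2,3,4,5-tetramethoxyphenol
Conditions: NaBH4, THF/MeOH, 0 °C; pH 7 buffer work-up
Reagents that add atoms: none
Why: Borohydride reduction of the aldehyde to the primary benzylic alcohol; cold, non-acidic work-up should keep the electron-rich salicyl alcohol from ionising to its quinone methide before it is wanted.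

**Step 5**
Reactants: 8 2-hydroxy-6-methoxybenzaldehyde
Product: 9 3-methoxy-2-vinylphenol
Conditions: Ph3PCH3Br (2.5 equiv), KOtBu (2.5 equiv), THF, 0 °C to rt; then aq. NH4Cl
Reagents that add atoms: methyltriphenylphosphonium bromide C[P+](c1ccccc1)(c1ccccc1)c1ccccc1.[Br-]
Why: Wittig methylenation with excess ylide, one equivalent serving as base for the phenol; the terminal alkene has no geometry to control and the phenoxide aldehyde should still react with the unstabilised ylide.

**Step 6**
Reactants: 7 6-(hydroxymethyl)-2,3,4,5-tetramethoxyphenol; 9 3-methoxy-2-vinylphenol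
Product: 11 (S)-3-methoxy-2-(5,6,7,8-tetramethoxychroman-2-yl)phenol, via ortho-quinone methide 10 (not isolated)
Conditions: TRIP [3,3'-bis(2,4,6-triisopropylphenyl)-1,1'-binaphthalene-2,2'-diyl hydrogen phosphate] (10 mol%, one enantiomer, of the sense that gives 11), 4 Å MS, toluene, 0 °C to rt; 7 added slowly to 9 (1.5 equiv)
Reagents that add atoms: none
Why: Proposed new method: the phosphoric acid protonates the benzylic hydroxyl of 7, which leaves as water with push from the ortho phenol and the C5 and C7 methoxyls, giving the unsubstituted quinone methide 10 hydrogen-bonded to the phosphate; the electron-rich terminal carbon of styrene 9 then attacks the methide carbon (C3–C4) and the ring A oxygen closes on the benzylic C2 (O1–C2). The closest known reaction type is the chiral phosphoric acid catalysed [4+2] addition of aryl-substituted ortho-quinone methides, generated from ortho-hydroxybenzyl alcohols, to ortho-hydroxystyrenes, which gives 2,4-diarylchromans. Ring C closes as the six-membered ring of an asynchronous hetero-Diels–Alder addition in which O1–C8a–C4a–C4 supplies four atoms and the alkene two; if the addition is stepwise, the second bond forms by 6-exo-trig capture of the C2 cation (quinoid ring B) by O1. The only new stereocentre, C2, is set by the catalyst: the phosphate bridges the quinone methide oxygen and the C2' hydroxyl of the styrene, so that one face of C2 is offered to O1 inside the pocket of the 3,3' aryl groups, (S) being required. The step needs regioselectivity (C4 to C3, O1 to C2), which the polarity of the styrene and the oxygen-stabilised C2 cation secure, and chemoselectivity against quinone methide self-condensation and phenol alkylation, which slow addition of 7 to excess 9 should favour. It also needs enantioface selectivity, which without an aryl group on the methide carbon rests on the dual hydrogen bonding alone and is the unproven point.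

**Step 7**
Reactants: 11 (S)-3-methoxy-2-(5,6,7,8-tetramethoxychroman-2-yl)phenol
Product: 12 (S)-3-methoxy-2-(5,6,7,8-tetramethoxychroman-2-yl)phenyl acetate
Conditions: Ac2O, pyridine, DMAP (cat.), CH2Cl2, rt
Reagents that add atoms: acetic anhydride CC(=O)OC(C)=O
Why: DMAP-catalysed acetylation of the only hydroxyl, which keeps the C2' oxygen from capturing the C4 cation of step 8 (a bridged ether would result) and makes ring B a poorer donor so that hydride loss from C2 is disfavoured.

**Step 8**
Reactants: 12 (S)-3-methoxy-2-(5,6,7,8-tetramethoxychroman-2-yl)phenyl acetate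
Product: 13 2-[(2S)-4-hydroxy-5,6,7,8-tetramethoxychroman-2-yl]-3-methoxyphenyl acetate as a mixture of C4 epimers
Conditions: DDQ (1.2 equiv), CH2Cl2/H2O (10:1), 0 °C to rt
Reagents that add atoms: water O
Why: DDQ benzylic oxidation by hydride abstraction, a known way to oxygenate C4 of electron-rich flavans: the C4 cation is stabilised by the C5 (ortho) and C7 (para) methoxyls and is captured by water, the acetylated ring B gives the competing C2 cation little support, C2 is not touched and the new C4 centre is removed in step 9.

**Step 9**
Reactants: 13 2-[(2S)-4-hydroxy-5,6,7,8-tetramethoxychroman-2-yl]-3-methoxyphenyl acetate (C4 epimers)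
Product: 14 (S)-3-methoxy-2-(5,6,7,8-tetramethoxy-4-oxochroman-2-yl)phenyl acetate
Conditions: Dess–Martin periodinane (1.3 equiv), pyridine, CH2Cl2, 0 °C to rt
Reagents that add atoms: none
Why: Dess–Martin oxidation of the secondary benzylic alcohol under pyridine-buffered conditions, which should bring both C4 epimers to one ketone without enolising toward C2 or ionising the benzylic alcohol.

**Step 10**
Reactants: 14 (S)-3-methoxy-2-(5,6,7,8-tetramethoxy-4-oxochroman-2-yl)phenyl acetate
Product: 16 (S)-2-(5-hydroxy-6,7,8-trimethoxy-4-oxochroman-2-yl)-3-methoxyphenyl acetate, via boron chelate 15 (not isolated)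
Conditions: BCl3 (2.5 equiv, 1 M in CH2Cl2), CH2Cl2, −78 to 0 °C; then H2O
Reagents that add atoms: none
Why: Chelation-controlled peri-demethylation: BCl3 binds the C4 carbonyl, chloride removes only the C5 methyl group to give the six-membered chelate 15, the other four methyl ethers lack this activation, and the low temperature should prevent Lewis-acid opening of the C2–O1 bond that would racemise C2.

**Step 11**
Reactants: 16 (S)-2-(5-hydroxy-6,7,8-trimethoxy-4-oxochroman-2-yl)-3-methoxyphenyl acetate
Product: 17 (S)-5-hydroxy-2-(2-hydroxy-6-methoxyphenyl)-6,7,8-trimethoxychroman-4-one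
Conditions: HCl (0.5 M) in MeOH, rt
Reagents that add atoms: none
Why: Acid-catalysed transesterification of the aryl acetate by methanol, chosen over basic hydrolysis because base opens 5-hydroxyflavanones to the chalcone by retro-oxa-Michael reaction and would racemise C2.

**Compound list**
1 | 1,2,3,4-tetramethoxybenzene | COc1ccc(OC)c(OC)c1OC | starting material
2 | N,N-dimethyl-(2,3,4,5-tetramethoxybenzylidene)iminium dichlorophosphate (not isolated) | C[N+](C)=Cc1cc(OC)c(OC)c(OC)c1OC.[O-]P(=O)(Cl)Cl | intermediate
3 | 2,3,4,5-tetramethoxybenzaldehyde | O=Cc1cc(OC)c(OC)c(OC)c1OC | intermediate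
4 | 2,3,4,5-tetramethoxyphenyl formate (not isolated) | O=COc1cc(OC)c(OC)c(OC)c1OC | intermediate
5 | 2,3,4,5-tetramethoxyphenol | Oc1cc(OC)c(OC)c(OC)c1OC | intermediate
6 | 2-hydroxy-3,4,5,6-tetramethoxybenzaldehyde | O=Cc1c(O)c(OC)c(OC)c(OC)c1OC | intermediate
7 | 6-(hydroxymethyl)-2,3,4,5-tetramethoxyphenol | OCc1c(O)c(OC)c(OC)c(OC)c1OC | intermediate
8 | 2-hydroxy-6-methoxybenzaldehyde | COc1cccc(O)c1C=O | starting material
9 | 3-methoxy-2-vinylphenol | COc1cccc(O)c1C=C | intermediate
10 | 2,3,4,5-tetramethoxy-6-methylidenecyclohexa-2,4-dien-1-one (not isolated) | C=C1C(=O)C(OC)=C(OC)C(OC)=C1OC | intermediate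
11 | (S)-3-methoxy-2-(5,6,7,8-tetramethoxychroman-2-yl)phenol | COc1cccc(O)c1[C@@H]1CCc2c(OC)c(OC)c(OC)c(OC)c2O1 | intermediate
12 | (S)-3-methoxy-2-(5,6,7,8-tetramethoxychroman-2-yl)phenyl acetate | COc1cccc(OC(C)=O)c1[C@@H]1CCc2c(OC)c(OC)c(OC)c(OC)c2O1 | intermediate
13 | 2-[(2S)-4-hydroxy-5,6,7,8-tetramethoxychroman-2-yl]-3-methoxyphenyl acetate (C4 epimers) | COc1cccc(OC(C)=O)c1[C@@H]1CC(O)c2c(OC)c(OC)c(OC)c(OC)c2O1 | intermediate
14 | (S)-3-methoxy-2-(5,6,7,8-tetramethoxy-4-oxochroman-2-yl)phenyl acetate | COc1cccc(OC(C)=O)c1[C@@H]1CC(=O)c2c(OC)c(OC)c(OC)c(OC)c2O1 | intermediate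
15 | (S)-2-[5-(dichloroboryloxy)-6,7,8-trimethoxy-4-oxochroman-2-yl]-3-methoxyphenyl acetate (not isolated) | COc1cccc(OC(C)=O)c1[C@@H]1CC(=O)c2c(OB(Cl)Cl)c(OC)c(OC)c(OC)c2O1 | intermediate
16 | (S)-2-(5-hydroxy-6,7,8-trimethoxy-4-oxochroman-2-yl)-3-methoxyphenyl acetate | COc1cccc(OC(C)=O)c1[C@@H]1CC(=O)c2c(O)c(OC)c(OC)c(OC)c2O1 | intermediate
17 | (S)-5-hydroxy-2-(2-hydroxy-6-methoxyphenyl)-6,7,8-trimethoxychroman-4-one | COc1cccc(O)c1[C@@H]1CC(=O)c2c(O)c(OC)c(OC)c(OC)c2O1 | target

**Step count**
Total: 11 steps. Longest linear sequence: 10 steps (steps 1–4 and 6–11, from 1 to 17); step 5 is the one-step second branch.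

**Steps most likely to fail**

1. Step 6 (the proposed new method). What may go wrong is weak enantioface discrimination at C2, because the methide carbon has no aryl group to fix its position in the catalyst pocket. The quinone methide may also be lost to self-condensation, and the styrene to acid-induced dimerisation. The fallback uses known chemistry and sets out from 7 and 9. The same cycloaddition is run with an achiral acid (diphenyl phosphate, toluene, rt); [4+2] additions of salicyl-alcohol-derived quinone methides to styrenes under thermal or achiral-acid conditions are established. This should give the racemic chroman F1. Preparative chromatography on a chiral stationary phase (amylose tris(3,5-dimethylphenylcarbamate)) should then deliver 11 and set aside the (R)-enantiomer F2. The route is rejoined at 11.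

2. Step 8. What may go wrong is that the C4 cation loses a C3 proton instead of taking up water. The flav-3-ene so formed would be dehydrogenated further by DDQ to a flavylium ion, with loss of the C2 centre; hydride abstraction at C2 is the second leak. The fallback sets out from 12 and changes both the oxidant class and the order of the endgame. Benzylic acetoxylation with Pb(OAc)4 in acetic acid, where the solvent captures the cation at once, should give the C4 acetate F3. Both acetates are then removed with LiOH in THF/H2O at the chroman-4-ol stage, where base cannot open ring C, to give the diol F4. MnO2 in CH2Cl2 should oxidise only the benzylic alcohol, giving the free-phenol flavanone F5. BCl3 (CH2Cl2, −78 to 0 °C) then cleaves the C5 methyl ether, so the route is rejoined at 17 and the acid methanolysis is not needed.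

3. Step 3. What may go wrong is slow or incomplete formylation, because the magnesium phenoxide of 5 is chelated by the neighbouring methoxyl and the one free position is flanked by a methoxyl. Prolonged heating may also oxidise the electron-rich phenol to a quinone. The fallback sets out from 5 and uses boron-templated ortho-hydroxymethylation (PhB(OH)2, paraformaldehyde, cat. propionic acid, toluene, reflux with water removal). This should give the cyclic phenylboronate F6, a storable masked form of the diol. Transesterification with pinacol (THF, rt) releases 7 just before step 6. Aldehyde 6 and the hydride reduction are by-passed, and the route is rejoined at 7.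

**Further compounds**
F1 | step 6 | racemic 3-methoxy-2-(5,6,7,8-tetramethoxychroman-2-yl)phenol | COc1cccc(O)c1C1CCc2c(OC)c(OC)c(OC)c(OC)c2O1
F2 | step 6 | (R)-3-methoxy-2-(5,6,7,8-tetramethoxychroman-2-yl)phenol | COc1cccc(O)c1[C@H]1CCc2c(OC)c(OC)c(OC)c(OC)c2O1
F3 | step 8 | (2S)-2-(2-acetoxy-6-methoxyphenyl)-5,6,7,8-tetramethoxychroman-4-yl acetate (C4 epimers) | COc1cccc(OC(C)=O)c1[C@@H]1CC(OC(C)=O)c2c(OC)c(OC)c(OC)c(OC)c2O1
F4 | step 8 | (2S)-2-(2-hydroxy-6-methoxyphenyl)-5,6,7,8-tetramethoxychroman-4-ol (C4 epimers) | COc1cccc(O)c1[C@@H]1CC(O)c2c(OC)c(OC)c(OC)c(OC)c2O1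
F5 | step 8 | (S)-2-(2-hydroxy-6-methoxyphenyl)-5,6,7,8-tetramethoxychroman-4-one | COc1cccc(O)c1[C@@H]1CC(=O)c2c(OC)c(OC)c(OC)c(OC)c2O1
F6 | step 3 | 5,6,7,8-tetramethoxy-2-phenyl-4H-benzo[d][1,3,2]dioxaborinine | COc1c(OC)c(OC)c2OB(c3ccccc3)OCc2c1OC
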